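**Retrosynthetic overview**
- Target ⇐ remove two blocking bromines (Pd/formate) ⇐ open an aryl δ‑lactone with MeMgBr, which gives the 3‑hydroxy‑3‑methylbutyl chain and frees 5‑OH.
- Key step: the pyranone ring (C) and the dimethylpyran ring (D) are closed in one pot on a dibrominated deoxybenzoin; HC(OEt)3 supplies C‑2 and prenal supplies the C5 unit.
- Deoxybenzoin ⇐ Friedel–Crafts acylation of 5,7‑dihydroxychroman‑2‑one with (2,4‑dihydroxyphenyl)acetic acid; lactone ⇐ phloroglucinol + acrylic acid.
- Ring order: lactone (temporary; it masks the side chain and leaves only one free phenol beside the ketone) → rings C and D together → lactone opened.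

Assumption: the target has no stereocentre and no stereogenic double bond, so it is achiral and no enantiocontrol is needed.

**Route**

Step 1
Reactants: 1 phloroglucinol; 2 acrylic acid
Product: 3 5,7-dihydroxychroman-2-one
Conditions: Amberlyst‑15, toluene, reflux (Dean–Stark)
Reagents that add atoms: acrylic acid C=CC(=O)O
Why: Acid‑catalysed Friedel–Crafts hydroarylation of acrylic acid by the electron‑rich arene followed by lactonisation onto the neighbouring phenol, and because phloroglucinol is threefold symmetric only one mono‑adduct can form.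

Step 2
Reactants: 3 5,7-dihydroxychroman-2-one; 4 (2,4-dihydroxyphenyl)acetic acid
Product: 5 8-[(2,4-dihydroxyphenyl)acetyl]-5,7-dihydroxychroman-2-one
Conditions: BF3·Et2O (neat), 70–75 °C, 2 h; aq. NaOAc work‑up
Reagents that add atoms: (2,4-dihydroxyphenyl)acetic acid OC(=O)Cc1ccc(O)cc1O
Why: Nencki‑type Friedel–Crafts C‑acylation by the BF3‑activated arylacetic acid, expected at C‑8 (para to the free 5‑OH, ortho to 7‑OH), so the ketone is flanked by one free phenol (the future O‑1) and the lactone oxygen.

Step 3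
Reactants: 5 8-[(2,4-dihydroxyphenyl)acetyl]-5,7-dihydroxychroman-2-one; 6 N-bromosuccinimide
Product: 7 6-bromo-8-[(5-bromo-2,4-dihydroxyphenyl)acetyl]-5,7-dihydroxychroman-2-one
Conditions: NBS (2.05 equiv), MeCN, −20 → 0 °C
Reagents that add atoms: N-bromosuccinimide O=C1CCC(=O)N1Br
Why: Electrophilic aromatic bromination takes the only open carbon of ring A (C‑6) and the most reactive carbon of the resorcinol ring (C‑5′, para to 2′‑OH), so the two bromines act as traceless blocking groups that leave C‑3′ as the single free activated carbon.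

Step 4
Reactants: 7 6-bromo-8-[(5-bromo-2,4-dihydroxyphenyl)acetyl]-5,7-dihydroxychroman-2-one; 8 triethyl orthoformate; 9 3-methylbut-2-enal (prenal)
Product: 11 6-bromo-9-(8-bromo-5-hydroxy-2,2-dimethyl-2H-chromen-6-yl)-5-hydroxy-3,4-dihydro-2H,10H-pyrano[2,3-f]chromene-2,10-dione, via bromo isoflavone lactone 10 (not isolated)
Conditions: HC(OEt)3 (3 equiv), pyridine, piperidine (5 mol %), 110 °C, EtOH distilled off; then prenal (3 equiv), 120 °C (sealed), same pot
Reagents that add atoms: triethyl orthoformate CCOC(OCC)OCC; 3-methylbut-2-enal CC(C)=CC=O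
Why: Orthoformate isoflavone synthesis (formylation of the active methylene, then 6‑endo addition–elimination by the only free ortho‑phenol) followed in the same pot by pyridine‑mediated chromenylation with prenal (Knoevenagel‑type attack of C‑3′, the only unblocked phenoxide carbon, dehydration to the o‑quinone methide and oxa‑6π electrocyclisation onto the more acidic, non‑chelated 4′‑oxygen) closes both heterocycles in one operation.

Step 5
Reactants: 11 6-bromo-9-(8-bromo-5-hydroxy-2,2-dimethyl-2H-chromen-6-yl)-5-hydroxy-3,4-dihydro-2H,10H-pyrano[2,3-f]chromene-2,10-dione; 12 methylmagnesium bromide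
Product: 13 8-bromo-3-(8-bromo-5-hydroxy-2,2-dimethyl-2H-chromen-6-yl)-5,7-dihydroxy-6-(3-hydroxy-3-methylbutyl)-4H-chromen-4-one
Conditions: MeMgBr (8 equiv), THF, −20 °C → rt; sat. NH4Cl quench (no strong acid)
Reagents that add atoms: methylmagnesium bromide C[Mg]Br
Why: Double Grignard addition to the activated aryl lactone gives the tertiary alcohol and frees 5‑OH, while the chromone is shielded as its electron‑rich magnesium phenoxide (a vinylogous carboxylate) and the aryl bromides are inert to MeMgBr.

Step 6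
Reactants: 13 8-bromo-3-(8-bromo-5-hydroxy-2,2-dimethyl-2H-chromen-6-yl)-5,7-dihydroxy-6-(3-hydroxy-3-methylbutyl)-4H-chromen-4-one
Product: 14 Kanzonol T
Conditions: Pd(OAc)2 (10 mol %), PPh3, HCO2Na, DMF/H2O, 80 °C
Reagents that add atoms: none
Why: Palladium‑catalysed transfer hydrodehalogenation (oxidative addition, formate decarboxylation, C–H reductive elimination) removes both blocking bromines without reducing the chromene C=C or disturbing the tertiary alcohol, and no stereocentre is involved.

**Compound list**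

1 | phloroglucinol | Oc1cc(O)cc(O)c1 | starting material
2 | acrylic acid | C=CC(=O)O | starting material
3 | 5,7-dihydroxychroman-2-one | O=C1CCc2c(O)cc(O)cc2O1 | intermediate
4 | (2,4-dihydroxyphenyl)acetic acid | OC(=O)Cc1ccc(O)cc1O | starting material
5 | 8-[(2,4-dihydroxyphenyl)acetyl]-5,7-dihydroxychroman-2-one | O=C1CCc2c(O)cc(O)c(C(=O)Cc3ccc(O)cc3O)c2O1 | intermediate
6 | N-bromosuccinimide | O=C1CCC(=O)N1Br | starting material
7 | 6-bromo-8-[(5-bromo-2,4-dihydroxyphenyl)acetyl]-5,7-dihydroxychroman-2-one | O=C1CCc2c(O)c(Br)c(O)c(C(=O)Cc3cc(Br)c(O)cc3O)c2O1 | intermediate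
8 | triethyl orthoformate | CCOC(OCC)OCC | starting material
9 | 3-methylbut-2-enal (prenal) | CC(C)=CC=O | starting material
10 | 6-bromo-9-(5-bromo-2,4-dihydroxyphenyl)-5-hydroxy-3,4-dihydro-2H,10H-pyrano[2,3-f]chromene-2,10-dione (bromo isoflavone lactone) | O=C1CCc2c(O)c(Br)c3occ(-c4cc(Br)c(O)cc4O)c(=O)c3c2O1 | intermediate (not isolated)
11 | 6-bromo-9-(8-bromo-5-hydroxy-2,2-dimethyl-2H-chromen-6-yl)-5-hydroxy-3,4-dihydro-2H,10H-pyrano[2,3-f]chromene-2,10-dione | O=C1CCc2c(O)c(Br)c3occ(-c4cc(Br)c5c(c4O)C=CC(C)(C)O5)c(=O)c3c2O1 | intermediate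
12 | methylmagnesium bromide | C[Mg]Br | starting material
13 | 8-bromo-3-(8-bromo-5-hydroxy-2,2-dimethyl-2H-chromen-6-yl)-5,7-dihydroxy-6-(3-hydroxy-3-methylbutyl)-4H-chromen-4-one | CC(C)(O)CCc1c(O)c(Br)c2occ(-c3cc(Br)c4c(c3O)C=CC(C)(C)O4)c(=O)c2c1O | intermediate
14 | Kanzonol T, 5,7-dihydroxy-6-(3-hydroxy-3-methylbutyl)-3-(5-hydroxy-2,2-dimethyl-2H-chromen-6-yl)-4H-chromen-4-one | CC(C)(O)CCc1c(O)cc2occ(-c3ccc4c(c3O)C=CC(C)(C)O4)c(=O)c2c1O | target

**Step count**
Total steps: 6. Longest linear sequence: 6 (1 → 3 → 5 → 7 → 11 → 13 → 14).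

**Steps most likely to fail, with fallbacks**

Step 4 (one‑pot double annulation). The condensation at the hindered C‑3′ may be slow, the pyran may close partly onto O‑2′, or the lactone may be ethanolysed before ring C has closed. Fallback: set out from 10, here isolated after the orthoformate stage. Friedel–Crafts C‑prenylation with 2‑methylbut‑3‑en‑2‑ol and BF3·Et2O (dioxane, 0–20 °C) at C‑3′, the only unblocked activated carbon, gives 6-bromo-9-[5-bromo-2,4-dihydroxy-3-(3-methylbut-2-en-1-yl)phenyl]-5-hydroxy-3,4-dihydro-2H,10H-pyrano[2,3-f]chromene-2,10-dione F1. DDQ (benzene, reflux) then closes the pyran by dehydrogenative cyclisation through the o‑quinone methide, and the route is rejoined at 11.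

Step 5 (Grignard addition next to a chromone). MeMgBr may attack C‑4 or C‑2 of the chromone, or the addition may stop at the methyl ketone. Fallback: set out from 7 and add MeMgBr before any chromone exists, with the ketone masked as its magnesium enolate/phenoxide. Opening the lactone gives 1-[3-bromo-2,4,6-trihydroxy-5-(3-hydroxy-3-methylbutyl)phenyl]-2-(5-bromo-2,4-dihydroxyphenyl)ethan-1-one F2. The orthoformate/prenal protocol of step 4 then runs through 8-bromo-3-(5-bromo-2,4-dihydroxyphenyl)-5,7-dihydroxy-6-(3-hydroxy-3-methylbutyl)-4H-chromen-4-one F3 and rejoins the route at 13. In this variant the pyranone closure must rely on the bromine‑flanked, more acidic phenol acting as the nucleophile while the alkyl‑flanked phenol stays hydrogen‑bonded to the ketone.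

Step 2 (Friedel–Crafts acylation with a free 2‑hydroxyarylacetic acid). Acylation may go partly to C‑6, and the 2′‑hydroxy ketone may cyclodehydrate to a 2‑arylbenzofuran in hot BF3·Et2O. Fallback: set out from 4 and dehydrate it (TsOH, toluene, Dean–Stark) to 6-hydroxy-1-benzofuran-2(3H)-one F4. In this lactone the 2‑oxygen is tied up as the leaving group, and it is used for ring‑opening Friedel–Crafts transacylation of 3 (cat. TfOH or BF3·Et2O, 25–40 °C), rejoining the route at 5.

Further compounds
F1 | step 4 | 6-bromo-9-[5-bromo-2,4-dihydroxy-3-(3-methylbut-2-en-1-yl)phenyl]-5-hydroxy-3,4-dihydro-2H,10H-pyrano[2,3-f]chromene-2,10-dione | O=C1CCc2c(O)c(Br)c3occ(-c4cc(Br)c(O)c(CC=C(C)C)c4O)c(=O)c3c2O1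
F2 | step 5 | 1-[3-bromo-2,4,6-trihydroxy-5-(3-hydroxy-3-methylbutyl)phenyl]-2-(5-bromo-2,4-dihydroxyphenyl)ethan-1-one | CC(C)(O)CCc1c(O)c(Br)c(O)c(C(=O)Cc2cc(Br)c(O)cc2O)c1O
F3 | step 5 | 8-bromo-3-(5-bromo-2,4-dihydroxyphenyl)-5,7-dihydroxy-6-(3-hydroxy-3-methylbutyl)-4H-chromen-4-one | CC(C)(O)CCc1c(O)c(Br)c2occ(-c3cc(Br)c(O)cc3O)c(=O)c2c1O
F4 | step 2 | 6-hydroxy-1-benzofuran-2(3H)-one | O=C1Cc2ccc(O)cc2O1
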